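## Retrosynthetic overview

1. Target gibberellin (C20 aldehyde, C7 and C19 acids, 15β-hydroxyl, 16-methylene) ⇐ 15β-ol ⇐ 16-methylene-15-one ⇐ ring D 15,16-dione ⇐ C15=C16 alkene; before that the C11 oxygen is removed, and the C7/C19 acids and the C20 aldehyde are carried as a 2-(trimethylsilyl)ethyl ester and a 19,20-lactol methyl ether.
2. Key disconnection: C8–C9 and C12–C13 together, by an intramolecular (4+3) cycloaddition of a cyclopenta-1,3-diene (ring D: C8, C15, C16, C13, C14) with a 2-alkoxyallyl cation (C9–C11–C12); rings B and C form in this one step.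
3. Enabling feature: rings C/D are a bicyclo[3.2.1]octane whose seven-membered ring C8–C9–C11–C12–C13–C16–C15 (bridged by C14) is a diene-plus-three-carbon-cation adduct; C20 is 1,3-diaxial to C19 on ring A and next to C9, so the oxygen on C11 can be tied to C20 (acylal of the 19,20-lactol, a temporary five-membered ring), which fixes the face of attack.
4. Ring A: C5 is the hub of three acetic acid arms (C4–C19, C10–C20, C6–C7) ⇒ methanetriacetic acid; catalytic desymmetrisation sets C5, cycloalkylation closes ring A, Ireland–Claisen sets C10, enolate methylation sets C4.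
5. Order of ring formation: A; the temporary O-heterocycles; D (attached as the diene); B and C together.

Key step: step 12

Remarks
- Gibberellane numbering is used throughout (ring A C1–C5, C10; ring B C5, C6, C8, C9, C10; ring C C8, C9, C11–C14; ring D C8, C14, C13, C16, C15); α/β as in the usual gibberellin drawing.
- Assumption: the target is written as the open aldehyde–acid; this form equilibrates with its 19,20-lactol, and the last step delivers that equilibrating material.
- Assumption: (DHQD)2AQN opens the enantiotopic carbonyl of 3 that leads to (R)-5; should the sense be opposite, the pseudo-enantiomer (DHQ)2AQN is used.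

## Route

Step 1
Reactants: 1 3-(carboxymethyl)pentanedioic acid (methanetriacetic acid)
Product: 2 2-(2,6-dioxooxan-4-yl)acetic acid
Conditions: Ac2O (1.1 equiv), toluene, 80 °C
Reagents that add atoms: none
Why: Cyclodehydration of a 1,5-diacid with acetic anhydride (anhydride formation) gives the six-membered glutaric anhydride, and because the three arms of 1 are equivalent only one mono-anhydride can form; no stereocenter.

Step 2
Reactants: 2 2-(2,6-dioxooxan-4-yl)acetic acid
Product: 3 methyl 2-(2,6-dioxooxan-4-yl)acetate
Conditions: CH2N2, Et2O, 0 °C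
Reagents that add atoms: diazomethane C=[N+]=[N-]
Why: O-Methylation of the free acid with diazomethane proceeds under neutral conditions that leave the anhydride closed and marks this arm as the future C19 ester; C5 stays prochiral.

Step 3
Reactants: 3 methyl 2-(2,6-dioxooxan-4-yl)acetate; 4 2-chloroprop-2-en-1-ol
Product: 5 (3R)-5-[(2-chloroprop-2-en-1-yl)oxy]-3-(2-methoxy-2-oxoethyl)-5-oxopentanoic acid
Conditions: 4 (2 equiv), (DHQD)2AQN (10 mol %), Et2O, −30 °C
Reagents that add atoms: none
Why: Cinchona-alkaloid-catalysed desymmetrising alcoholysis of a prochiral 3-substituted glutaric anhydride, in which the catalyst activates the alcohol by general-base catalysis and selects one enantiotopic carbonyl, sets C5 and leaves the three arms as methyl ester (C19 arm), 2-chloroallyl ester (C20 arm) and free acid (C7 arm).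

Step 4
Reactants: 5 (3R)-hemiester; 6 1,3-diiodopropane
Product: 7 ring A acid (cyclohexane with the C19 methyl ester on C4 and the C20 2-chloroallyl ester on C10 and the CH2CO2H arm on C5; epimer mixture at C4 and C10)
Conditions: LiN(iPr)2 (3.2 equiv), THF/DMPU, −78 °C; then 6, −78 → −20 °C; aq. HCl
Reagents that add atoms: none
Why: Cycloalkylation of a diester bis-enolate with a 1,3-dihalide (intermolecular alkylation, then 6-exo-tet closure) joins the two ester α-carbons C4 and C10 because the carboxylate arm is not enolised at −78 °C; C5 is untouched, and C4 and C10 are re-made in steps 5 and 6 so their configuration here does not matter.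

Step 5
Reactants: 7 ring A acid
Product: 9 C10-quaternary diacid (10β-CH2C(Cl)=CH2; 10α-CO2H; C4 epimer mixture), via silyl ketene acetal 8 (not isolated)
Conditions: LiN(iPr)2 (3.5 equiv), Me3SiCl (4 equiv), THF, −78 → 50 °C; aq. HCl
Reagents that add atoms: none
Why: Ireland–Claisen rearrangement, in which only the ketene acetal of the 2-chloroallyl ester can undergo the [3,3] shift, forms the C10–C9 bond on the face away from the neighbouring C5 side chain (held axial by allylic strain), so C9 ends up trans to C6 and C20 is released as the free, axial acid.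

Step 6
Reactants: 9 C10-quaternary diacid
Product: 10 ring A diacid ester (4β-methyl; 4α-CO2Me; 5β-H; 10α-CO2H; 10β-chloroallyl)
Conditions: LiN(iPr)2 (3.3 equiv), THF/DMPU, −78 °C; MeI, −78 → −40 °C; aq. HCl
Reagents that add atoms: iodomethane CI
Why: Ester enolate alkylation at C4, the only ester α-position (the two carboxylates are not enolised at −78 °C), takes MeI from the equatorial direction, anti to the axial C20 carboxylate, so the methyl group becomes equatorial (trans to the C5 side chain) and the C19 ester axial.

Step 7
Reactants: 10 ring A diacid ester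
Product: 12 bromomethyl methoxy spiro-lactone acid (C20(=O)–O–C11(OMe)(CH2Br)–C9H2 on C10), via chloro lactone 11 (not isolated)
Conditions: NBS (1.1 equiv), NaHCO3, MeOH/CH2Cl2, −20 → 0 °C; then aq. NaH2PO4
Reagents that add atoms: N-bromosuccinimide O=C1CCC(=O)N1Br; methanol CO
Why: Bromolactonisation (bromonium formation at the 2-chloroallyl alkene, 5-exo attack of the C20 carboxylate on the chlorine-stabilised C11 cation, methanolysis of the chloro acylal) turns the side chain into a masked C11 bromomethyl ketone joined to C20 through oxygen; C11 forms as an epimer mixture that is irrelevant because C11 becomes trigonal in step 12.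

Step 8
Reactants: 12 bromomethyl methoxy spiro-lactone acid
Product: 14 acylal lactone acid (C20 is the acylal carbon of the 19,20-lactol lactone and its second oxygen is bound to C11), via lactol 13 (not isolated)
Conditions: iBu2AlH (2.2 equiv), CH2Cl2, −78 °C, then 0 °C; aq. KNaC4H4O6 (potassium sodium tartrate); PPTS (cat.), CH2Cl2, rt
Reagents that add atoms: none
Why: Partial reduction of a lactone to the lactol with iBu2AlH (the five-membered acyloxy-ketal lactone is far more electrophilic than the axial tertiary C19 ester, and the C7 acid is masked as its aluminium carboxylate) is followed by translactonisation of the lactol oxygen onto the 1,3-diaxial C19 ester; hydride enters anti to the C19 ester, so the new C20–O bond points toward C19 and C20 is fixed with its other oxygen toward C11.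

Step 9
Reactants: 14 acylal lactone acid
Product: 15 acylal lactone 2-(trimethylsilyl)ethyl ester
Conditions: Me3SiCH2CH2OH, DCC, DMAP (cat.), CH2Cl2, 0 °C → rt
Reagents that add atoms: 2-(trimethylsilyl)ethanol C[Si](C)(C)CCO
Why: Steglich esterification of the only free acid (C7) gives an ester that can be enolised in step 10 and is later cleaved by fluoride at the remote silicon, which avoids hydrolysis of the hindered C7 ester; no stereocenter.

Step 10
Reactants: 15 acylal lactone 2-(trimethylsilyl)ethyl ester; 16 cyclopent-2-en-1-one
Product: 17 1-hydroxycyclopent-2-en-1-yl ester (tertiary allylic alcohol on C8; diastereomer mixture at C6 and C8)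
Conditions: LiN(iPr)2 (1.1 equiv), THF, −78 °C; 16; AcOH, −78 °C
Reagents that add atoms: none
Why: Aldol-type 1,2-addition of the lithium ester enolate (C6 is the only enolisable position) to the enone carbonyl at low temperature builds the congested C6–C8 bond; the mixtures at C6 and C8 are tolerated because C8 becomes trigonal in step 11 and C6 is equilibrated in step 15.

Step 11
Reactants: 17 1-hydroxycyclopent-2-en-1-yl ester
Product: 18 cyclopenta-1,3-dienyl ester (drawn as the 1-substituted isomer; C6 mixture)
Conditions: Burgess reagent, benzene, 50 °C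
Reagents that add atoms: none
Why: Burgess dehydration (syn elimination of the sulfamate ester) of the tertiary allylic alcohol toward the ring CH2 gives the cyclopentadiene, whose 1- and 2-substituted isomers interconvert by 1,5-hydrogen shifts at room temperature; no stereocenter is formed.

Step 12
Reactants: 18 cyclopenta-1,3-dienyl ester
Product: 22 tetracyclic keto lactol (C11 ketone; C15=C16 alkene; free 19,20-lactol; C6 mixture), via enol ether bromide 19 (not isolated), via alkoxyallyl cation 20 (not isolated), via oxocarbenium adduct 21 (not isolated)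
Conditions: Me3SiOTf (1.1 equiv), iPr2NEt (1.5 equiv), CH2Cl2, −78 °C; then AgBF4 (1.2 equiv), CH2Cl2/MeNO2, −78 → −30 °C; aq. NaHCO3, 0 °C
Reagents that add atoms: water O
Why: Me3SiOTf ionises the ketal at C11 (loss of MeOSiMe3) and the amine removes a C9 proton to give the cyclic enol ether 19, AgBF4 then abstracts the allylic bromide to give the 2-alkoxyallyl cation 20 (C9–C11–C12), which adds with its termini C9 and C12 to the diene termini C8 and C13 of the tethered cyclopenta-1,3-diene to give oxocarbenium ion 21, and water at C11 releases the C11 ketone and the 19,20-lactol. The closest known reaction type is the (4+3) cycloaddition of 2-alkoxyallyl (oxyallyl-type) cations, made from 2-alkoxyallyl halides and silver salts, with cyclopentadiene, and its intramolecular version with a three-atom tether. Ring B closes through the C8–C9 bond as a five-membered ring over the tether C6–C5–C10, and ring C closes through the C12–C13 bond together with the seven-membered ring C8–C9–C11–C12–C13–C16–C15 that the C14 methylene bridges (bicyclo[3.2.1]octene). C9 is set because the diene, tied to C5, can reach only the C5 face of the flat cation while the O–C20 ring keeps C11 cis to C20 on ring B (H9 β); C8 and C13 are set because C10 is held at the E position of the cation and the short tether then fits only the extended transition state, with C11 under the C14 methylene, so that the C15=C16 bridge ends up β and C10 axial on ring C. The step needs facial selectivity (ring C on the hindered C20 face of ring B), secured by the C20–O–C11 tether rather than by sterics, site selectivity among the equilibrating cyclopentadiene isomers, secured because only the 1-substituted isomer has C8 as a diene terminus within reach of the tether, and ionisation at the ketal before the acylal at C20, secured by the more basic methoxy oxygen at −78 °C. C6 passes through as a mixture that is corrected in step 15.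

Step 13
Reactants: 22 tetracyclic keto lactol
Product: 23 keto methoxy lactone (19,20-lactol methyl ether; C20 epimer mixture)
Conditions: MeOH, PPTS (cat.), rt; aq. NaHCO3
Reagents that add atoms: methanol CO
Why: Acid-catalysed acetalisation of the lactol (pseudo-acid to pseudo-ester) masks the latent C20 aldehyde as a methoxy lactone while the hindered C11 ketone stays free; the C20 epimers are irrelevant.

Step 14
Reactants: 23 keto methoxy lactone
Product: 25 C11-methylene methoxy lactone (C15=C16 alkene; C6 mixture), via tosylhydrazone 24 (not isolated)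
Conditions: TsNHNH2 (1.2 equiv), PPTS (cat.), THF, 45 °C; then catecholborane (3 equiv), CHCl3, 0 °C; then NaOAc·3H2O, 60 °C
Reagents that add atoms: none
Why: Deoxygenation of the C11 ketone through its tosylhydrazone (Caglioti-type reduction with catecholborane, then sulfinate elimination and loss of N2) removes the auxiliary oxygen of the key step under conditions that should spare the esters, the acylal and the C15=C16 alkene; no stereocenter is changed.

Step 15
Reactants: 25 C11-methylene methoxy lactone
Product: 26 6β-ester (H6 α)
Conditions: KOtBu (0.3 equiv), tBuOH/THF, 40 °C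
Reagents that add atoms: none
Why: Base-mediated epimerisation through the C7 ester enolate should converge the C6 mixture on the more stable 6β-ester, in which C7 is trans to C4 and away from the axial C19 carbonyl; C6 is set under thermodynamic control.

Step 16
Reactants: 26 6β-ester
Product: 27 15,16-dione
Conditions: KMnO4, Ac2O, 0 °C → rt
Reagents that add atoms: potassium permanganate [K+].[O-][Mn](=O)(=O)=O
Why: Permanganate oxidation of a 1,2-disubstituted alkene in acetic anhydride gives the α-diketone directly, and neither carbonyl can enolise (C8 quaternary, C13 bridgehead); no stereocenter.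

Step 17
Reactants: 27 15,16-dione
Product: 28 16-methylene-15-one
Conditions: Ph3PCH3Br (1.1 equiv), KN(SiMe3)2 (1.05 equiv), THF, 0 °C; then 27, −78 → 0 °C
Reagents that add atoms: methylenetriphenylphosphorane C=P(c1ccccc1)(c1ccccc1)c1ccccc1
Why: Wittig methylenation should occur at the C16 carbonyl (next to the C13 bridgehead hydrogen) rather than at the C15 carbonyl shielded by the quaternary C8, as in the mono-methylenation of non-enolisable bicyclic 1,2-diones; no stereocenter.

Step 18
Reactants: 28 16-methylene-15-one
Product: 29 15β-alcohol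
Conditions: NaBH4, CeCl3·7H2O, MeOH, −78 °C
Reagents that add atoms: none
Why: Luche 1,2-reduction of the exocyclic enone delivers hydride to C15 from the exo face (the side of the C14 methylene, away from the C11–C12 bridge), which gives the endo 15β-alcohol.

Step 19
Reactants: 29 15β-alcohol
Product: 31 target gibberellin (C20 aldehyde; C7 acid; C19 acid; 15β-hydroxyl; 16-methylene), via methoxy lactone acid 30 (not isolated)
Conditions: Bu4NF (3 equiv), THF, rt; then LiOH (1 M aq.), rt; then 0.5 M HCl to pH 3, 0 °C
Reagents that add atoms: water O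
Why: Fluoride-induced fragmentation of the 2-(trimethylsilyl)ethyl ester frees the C7 acid and hydroxide then opens the methoxy lactone (acylal hydrolysis) to the C19 carboxylate and the C20 aldehyde, which on acidification give the target; no stereocenter is touched.

## Compound list

1 | 3-(carboxymethyl)pentanedioic acid (methanetriacetic acid) | OC(=O)CC(CC(=O)O)CC(=O)O | starting material
2 | 2-(2,6-dioxooxan-4-yl)acetic acid | OC(=O)CC1CC(=O)OC(=O)C1 | intermediate
3 | methyl 2-(2,6-dioxooxan-4-yl)acetate | COC(=O)CC1CC(=O)OC(=O)C1 | intermediate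
4 | 2-chloroprop-2-en-1-ol | C=C(Cl)CO | starting material
5 | (3R)-5-[(2-chloroprop-2-en-1-yl)oxy]-3-(2-methoxy-2-oxoethyl)-5-oxopentanoic acid | COC(=O)C[C@H](CC(=O)OCC(Cl)=C)CC(=O)O | intermediate
6 | 1,3-diiodopropane | ICCCI | starting material
7 | 2-[2-{[(2-chloroprop-2-en-1-yl)oxy]carbonyl}-6-(methoxycarbonyl)cyclohexyl]acetic acid; C5 as in 5, epimer mixture at C4 and C10 | C=C(Cl)COC(=O)C1CCCC(C(=O)OC)[C@H]1CC(=O)O | intermediate
8 | tris-silylated form of 7: trimethylsilyl ester at C7, silyl ketene acetals at C10 and C4 | C=C(Cl)COC(O[Si](C)(C)C)=C1CCCC(=C(OC)O[Si](C)(C)C)[C@H]1CC(=O)O[Si](C)(C)C | intermediate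
9 | 2-(carboxymethyl)-1-(2-chloroprop-2-en-1-yl)-3-(methoxycarbonyl)cyclohexane-1-carboxylic acid; 10α-CO2H, chloroallyl trans to the C5 arm, C4 epimers | C=C(Cl)C[C@]1(C(=O)O)CCCC(C(=O)OC)[C@H]1CC(=O)O | intermediate
10 | 2-(carboxymethyl)-1-(2-chloroprop-2-en-1-yl)-3-(methoxycarbonyl)-3-methylcyclohexane-1-carboxylic acid; 4β-Me, 4α-CO2Me, 5β-H, 10α-CO2H | C=C(Cl)C[C@]1(C(=O)O)CCC[C@@](C)(C(=O)OC)[C@H]1CC(=O)O | intermediate
11 | chloro lactone: spiro γ-lactone C20(=O)–O–C11(Cl)(CH2Br) on C10 | BrCC2(Cl)C[C@]1(C(=O)O2)CCC[C@@](C)(C(=O)OC)[C@H]1CC(=O)O | intermediate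
12 | 2-[3-(bromomethyl)-3-methoxy-7-(methoxycarbonyl)-7-methyl-1-oxo-2-oxaspiro[4.5]decan-6-yl]acetic acid; ring A as in 10, C11 epimers | BrCC2(OC)C[C@]1(C(=O)O2)CCC[C@@](C)(C(=O)OC)[C@H]1CC(=O)O | intermediate
13 | lactol of 12 (C20H(OH)–O–C11) | BrCC2(OC)C[C@]1(C(O)O2)CCC[C@@](C)(C(=O)OC)[C@H]1CC(=O)O | intermediate
14 | acylal lactone acid: C20H bonded to O–C19(=O) (six-membered lactone across C4/C10) and to O–C11 (five-membered ketal ring; C11 bears OMe and CH2Br); C7 free acid | BrCC2(OC)C[C@]1([C@@H](O2)O3)CCC[C@@](C)(C3=O)[C@H]1CC(=O)O | intermediate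
15 | 2-(trimethylsilyl)ethyl ester of 14 | BrCC2(OC)C[C@]1([C@@H](O2)O3)CCC[C@@](C)(C3=O)[C@H]1CC(=O)OCC[Si](C)(C)C | intermediate
16 | cyclopent-2-en-1-one | O=C1C=CCC1 | starting material
17 | 15 carrying a 1-hydroxycyclopent-2-en-1-yl group on C6 (C6 and C8 mixtures) | BrCC2(OC)C[C@]1([C@@H](O2)O3)CCC[C@@](C)(C3=O)[C@H]1C(C(=O)OCC[Si](C)(C)C)C4(O)C=CCC4 | intermediate
18 | 15 carrying a cyclopenta-1,3-dien-1-yl group on C6 (C6 mixture; equilibrates with the 2-substituted isomer) | BrCC2(OC)C[C@]1([C@@H](O2)O3)CCC[C@@](C)(C3=O)[C@H]1C(C(=O)OCC[Si](C)(C)C)C4=CC=CC4 | intermediate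
19 | cyclic enol ether bromide (C9=C11 in the five-membered O-ring; CH2Br on C11) | BrCC2=C[C@]1([C@@H](O2)O3)CCC[C@@](C)(C3=O)[C@H]1C(C(=O)OCC[Si](C)(C)C)C4=CC=CC4 | intermediate
20 | cyclic 2-alkoxyallyl cation (C9–C11–C12) tetrafluoroborate | [CH2+]C2=C[C@]1([C@@H](O2)O3)CCC[C@@](C)(C3=O)[C@H]1C(C(=O)OCC[Si](C)(C)C)C4=CC=CC4.F[B-](F)(F)F | intermediate
21 | (4+3) adduct as C11 oxocarbenium tetrafluoroborate (O on C11 still bound to C20) | C=1[C@@H]2CC(=[O+]5)[C@H]3[C@]4([C@@H]5O6)CCC[C@@](C)(C6=O)[C@H]4C(C(=O)OCC[Si](C)(C)C)[C@]3(C2)C=1.F[B-](F)(F)F | intermediate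
22 | tetracyclic keto lactol: C11 ketone, C15=C16 alkene, 19,20-lactol (C20 OH), C7 2-(trimethylsilyl)ethyl ester, C6 mixture | C=1[C@@H]2CC(=O)[C@H]3[C@]4(C(O)O5)CCC[C@@](C)(C5=O)[C@H]4C(C(=O)OCC[Si](C)(C)C)[C@]3(C2)C=1 | intermediate
23 | methyl ether of lactol 22 (C20 OMe, epimers) | C=1[C@@H]2CC(=O)[C@H]3[C@]4(C(OC)O5)CCC[C@@](C)(C5=O)[C@H]4C(C(=O)OCC[Si](C)(C)C)[C@]3(C2)C=1 | intermediate
24 | C11 tosylhydrazone of 23 | C=1[C@@H]2CC(=NNS(=O)(=O)c6ccc(C)cc6)[C@H]3[C@]4(C(OC)O5)CCC[C@@](C)(C5=O)[C@H]4C(C(=O)OCC[Si](C)(C)C)[C@]3(C2)C=1 | intermediate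
25 | C11-methylene compound (C6 mixture) | C=1[C@@H]2CC[C@H]3[C@]4(C(OC)O5)CCC[C@@](C)(C5=O)[C@H]4C(C(=O)OCC[Si](C)(C)C)[C@]3(C2)C=1 | intermediate
26 | 6β-ester (H6 α) | C=1[C@@H]2CC[C@H]3[C@]4(C(OC)O5)CCC[C@@](C)(C5=O)[C@H]4[C@H](C(=O)OCC[Si](C)(C)C)[C@]3(C2)C=1 | intermediate
27 | 15,16-dione | O=C1[C@@H]2CC[C@H]3[C@]4(C(OC)O5)CCC[C@@](C)(C5=O)[C@H]4[C@H](C(=O)OCC[Si](C)(C)C)[C@]3(C2)C1=O | intermediate
28 | 16-methylene-15-one | C=C1[C@@H]2CC[C@H]3[C@]4(C(OC)O5)CCC[C@@](C)(C5=O)[C@H]4[C@H](C(=O)OCC[Si](C)(C)C)[C@]3(C2)C1=O | intermediate
29 | 15β-alcohol | C=C1[C@@H]2CC[C@H]3[C@]4(C(OC)O5)CCC[C@@](C)(C5=O)[C@H]4[C@H](C(=O)OCC[Si](C)(C)C)[C@]3(C2)[C@@H]1O | intermediate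
30 | C7 acid with intact 19,20-methoxy lactone | C=C1[C@@H]2CC[C@H]3[C@]4(C(OC)O5)CCC[C@@](C)(C5=O)[C@H]4[C@H](C(=O)O)[C@]3(C2)[C@@H]1O | intermediate
31 | target gibberellin: tetracyclic gibberellane 7,19-dioic acid with C20 as the aldehyde, a 15β-hydroxyl and the 16-methylene group | C=C1[C@@H]2CC[C@H]3[C@]4(C=O)CCC[C@@](C)(C(=O)O)[C@H]4[C@H](C(=O)O)[C@]3(C2)[C@@H]1O | target

## Step count and risks

Total step count: 19. Longest linear sequence: 19 steps (from 1; compounds 4, 6 and 16 are bought).

Steps most likely to fail:

Step 12. The ketal may not ionise cleanly: ionisation at the acylal carbon C20 would break the tether, the cyclopentadiene may oligomerise under the Lewis acid, or the cation may lose a proton before the second bond forms. The fallback sets out from 18 and returns at 22. The ketal of 18 is hydrolysed with aqueous acetic acid in THF at room temperature to bromo ketone lactol F1. F1 is then treated with Et3N in CF3CH2OH at 0 °C to room temperature, where enolisation toward C9 and loss of bromide generate the oxyallyl species under basic conditions. The lactol hydroxyl can hydrogen-bond to the oxyallyl oxygen and so still guide C11 to the C20 face, and the intramolecular (4+3) cycloaddition should give 22 directly.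

Step 11. Elimination may run toward the acidic C6–H instead of the ring CH2, which would give an exocyclic cyclopentenylidene ester in place of the cyclopentadiene. The fallback sets out from 15 and returns at 18. The ester enolate of 15 (LiN(iPr)2, THF, −78 °C) is brominated with CBr4 to α-bromo ester F2, and F2 is substituted with sodium cyclopentadienide (NaC5H5, THF, 0 °C). The 5-substituted cyclopentadiene formed first should isomerise by 1,5-hydrogen shifts to the same equilibrium mixture 18, so no elimination is needed.

Step 4. The bis-enolate may oligomerise with the diiodide, or the allylic ester enolate may undergo a premature [3,3] shift on warming. The fallback sets out from 5 and returns at 7. Compound 5 is alkylated once with 1-bromo-3-chloropropane (LiN(iPr)2 2.1 equiv, THF, −78 °C) to ω-chloropropyl ester F3; both regioisomers lead to the same ring. F3 is isolated and cyclised in a separate, dilute enolate alkylation (KN(SiMe3)2, Bu4NI cat., THF, −40 °C) to 7.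

## Further compounds

F1 | step 12 | bromo ketone lactol (free C11 ketone with CH2Br, free 19,20-lactol, cyclopentadienyl ester) | BrCC(=O)C[C@]1(C(O)O3)CCC[C@@](C)(C3=O)[C@H]1C(C(=O)OCC[Si](C)(C)C)C4=CC=CC4
F2 | step 11 | α-bromo ester (C6 bromide of 15) | BrCC2(OC)C[C@]1([C@@H](O2)O3)CCC[C@@](C)(C3=O)[C@H]1C(Br)C(=O)OCC[Si](C)(C)C
F3 | step 4 | ω-chloropropyl hemiester (isomer alkylated next to the methyl ester) | COC(=O)C(CCCCl)[C@H](CC(=O)OCC(Cl)=C)CC(=O)O
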